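The numbers in the tables were computed with made-up constants, and the scatter is random.

In this stirred vessel a substrate meets a partner fed in at a steady rate, and the earlier runs show substrate passing to intermediate A and on to side product; I count two partners for each side product.

| setting | Wednesday's | Sunday's | Monday's | flask |
|---|---|---|---|---|
| substrate | 22 mM | 34 mM | 45 mM | 45 mM |
| partner | 1.8 equiv (fed, over 5.0 h) | 1.8 equiv (fed, over 5.0 h) | 3.6 equiv (fed, over 5.0 h) | 1.80 equiv (fed, over 5.0 h) |
| remark | run made earlier; the fed solution adds 1.0 times the starting volume | run made earlier; the fed solution adds 1.0 times the starting volume | run made earlier; the fed solution adds 1.0 times the starting volume | the fed solution adds 1.0 times the starting volume |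
| time |  |  |  | 8.0 h |

| run | time / h | side product / % | intermediate B / % | intermediate A / % | isomer of the product / % | substrate / % | target / % |
|---|---|---|---|---|---|---|---|
| Wednesday's | 1.00 | 2.5 | 0 | 8.8 | 0 | 89.8 | 0 |
| Wednesday's | 3.00 | 17.2 | 0 | 21.6 | 0 | 59.4 | 1.9 |
| Wednesday's | 5.00 | 39.8 | 0 | 18.5 | 0 | 34.2 | 3.5 |
| Wednesday's | 8.00 | 61.5 | 1.7 | 11.6 | 1.9 | 20.6 | 1.9 |
| Sunday's | 1.00 | 2.1 | 0 | 9.4 | 0.4 | 87.8 | 0 |
| Sunday's | 3.00 | 22.3 | 0.5 | 21.4 | 0.7 | 53.7 | 1.0 |
| Sunday's | 5.00 | 50.4 | 0 | 13.8 | 0 | 28.6 | 3.3 |
| Sunday's | 8.00 | 67.2 | 0 | 8.9 | 2.7 | 18.1 | 4.0 |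
| Monday's | 0.667 | 2.7 | 0 | 9.8 | 0 | 85.0 | 0 |
| Monday's | 1.33 | 15.7 | 0 | 20.9 | 0 | 61.8 | 1.1 |
| Monday's | 3.00 | 59.0 | 0 | 13.5 | 0.9 | 21.4 | 4.0 |
| Monday's | 8.00 | 92.6 | 0 | 2.2 | 0.1 | 0 | 6.4 |

(standard deviation of a reading: 1 percentage point)

- charges are per starting volume, the dose included; the dosed solution carries all of it

1. where most of what was charged as substrate, at 8.0 h is found (intermediate A / intermediate B / side product / isomer of the product / target / substrate)
2. the largest share itself, whichever of these holds it, in percent of the substrate charged

For the flask, the cover is 0.900: half the equivalents of partner, which is the fraction of the substrate charged that the partner can carry through both additions. That is below one, so in the flask partner is the limiting reagent. Monday's cover was 1.80, and there side product and target together reach 99.0%.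

Now the ladder of rates, as fractions of the charge. The flask's feed brings 0.360 h⁻¹ of partner, and Sunday's run has the same feed. In Sunday's run, side product grew at a reading of 0.141 h⁻¹ late in the feed, so at two partners each it took up partner more slowly than the feed supplied it. After the feed, side product in Sunday's run slowed to a reading of 0.0560 h⁻¹, so you should expect a slow tail. At the last reading, Wednesday's run stood at 0.683 of this cover and Sunday's at 0.747. Carrying that rise with concentration on to this flask, I would commit to side product at about 72.4%.

The forecast also names side product, at 70%, a little below my figure; it extrapolates partner use across concentrations and says that the flask “has the same 1.8 equiv as those runs, so it is partner-limited”.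

    substrate + partner → intermediate A (k = 0.0100 M⁻¹ s⁻¹)
    partner + intermediate A ⇌ intermediate B (K = 5.20 M⁻¹, k = 0.00260 M⁻¹ s⁻¹)
    partner + intermediate A → side product (k = 0.0230 M⁻¹ s⁻¹)
    intermediate B → target (k = 0.00190 s⁻¹)
    intermediate B → decomposed reagent (k = 8.00 × 10⁻⁴ s⁻¹)
    target ⇌ isomer of the product (K = 0.160, k = 4.30 × 10⁻⁴ s⁻¹)

The flask gives side product at 71.2%, which is 0.792 of its cover, with 8.6% of the partner still unbound. For the forecast to be wrong, a run would have to show another species on top, and one neighbour does. The neighbour charged with 0.450 equiv has a cover of 0.225, and its side product reaches 11.2%, under that cover. Its intermediate A stands at 19.9%, its partner is down to 1.1%, and substrate now holds the most, at 67.8%.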